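**Plan**
1. Retrosynthetic cuts, in order: the C6'–CH2OH bond of ring B (to an aryl triflate and CO); the C1'–C6' bond of ring B (Claisen); the O1–C6 bond of a 2-pyrone (lactonization); the alkyne–alkene bond (Sonogashira); the ring A O–CH2 bond (propargylation); the ring A C1–CO2 bond (anionic Fries shift); the carbinol–isobutyl bond (Grignard).
2. Enabling feature: ring B has its ether oxygen at C1', OH at C2', CH3 at C4' and CH2OH at C6', so it is a 2-aryloxy-5-methylresorcinol with one OH exchanged for CH2OH. That symmetric resorcinol is the Claisen product of a methoxide-opened 6-(aryloxymethyl)-4-methyl-2-pyrone, so the crowded ether oxygen is attached to an sp3 carbon before ring B exists.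
3. Forward order: ring A is bought as 4-hydroxy-2-methoxybenzaldehyde and given its side chain and carboxyl; the pyrone is closed on the propargyl ether; ring B is made from the pyrone; a temporary seven-membered depsidone lactone tells the two ring B hydroxyls apart and is opened at the end.
4. Stereochemistry: the single (S)-carbinol comes from asymmetric transfer hydrogenation of the aryl isobutyl ketone with RuCl[(S,S)-TsDPEN](p-cymene) and is carried as its TBS ether.

Key step: step 13

Remark: ring A is numbered from the carboxyl-bearing carbon (OMe at C2, carbinol at C3, ether oxygen at C6), ring B with primes from the ether carbon C1'; TBS is tert-butyldimethylsilyl; the iodoenoate 13 is assumed to be made, not bought.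

**Step 1**
Reactants: 1 4-hydroxy-2-methoxybenzaldehyde; 2 di-tert-butyl dicarbonate
Product: 3 tert-butyl 4-formyl-3-methoxyphenyl carbonate
Conditions: Boc2O, DMAP (cat.), CH2Cl2, 0 °C to rt
Reagents that add atoms: di-tert-butyl dicarbonate (2), CC(C)(C)OC(=O)OC(=O)OC(C)(C)C
Why: DMAP-catalysed O-acylation of the phenol should give the aryl carbonate, which masks the phenol for the Grignard step and later supplies the ring A carboxyl.

**Step 2**
Reactants: 3 tert-butyl 4-formyl-3-methoxyphenyl carbonate; 4 isobutylmagnesium bromide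
Product: 5 racemic tert-butyl 4-(1-hydroxy-3-methylbutyl)-3-methoxyphenyl carbonate
Conditions: iBuMgBr, THF, −78 °C; aq. NH4Cl at −78 °C
Reagents that add atoms: isobutylmagnesium bromide (4), CC(C)C[Mg]Br
Why: Grignard addition to the aldehyde should outrun attack on the hindered tert-butyl carbonate at low temperature, and the racemic stereocenter is erased in step 3.

**Step 3**
Reactants: 5 racemic tert-butyl 4-(1-hydroxy-3-methylbutyl)-3-methoxyphenyl carbonate
Product: 6 tert-butyl 3-methoxy-4-(3-methylbutanoyl)phenyl carbonate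
Conditions: MnO2 (activated, excess), CH2Cl2, rt
Reagents that add atoms: none
Why: MnO2 oxidation of an electron-rich benzylic alcohol is mild and should leave the carbonate untouched.

**Step 4**
Reactants: 6 tert-butyl 3-methoxy-4-(3-methylbutanoyl)phenyl carbonate
Product: 7 tert-butyl 4-[(1S)-1-hydroxy-3-methylbutyl]-3-methoxyphenyl carbonate
Conditions: RuCl[(S,S)-TsDPEN](p-cymene) (1 mol%), HCO2H–Et3N (5:2), CH2Cl2, 30 °C
Reagents that add atoms: none
Why: In this asymmetric transfer hydrogenation of an aryl alkyl ketone, the CH–π contact between the substrate arene and the cymene ligand fixes the hydride face, so the (S,S)-ligand should give the (S)-alcohol as with other aryl alkyl ketones, and the buffered formate medium should spare the carbonate.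

**Step 5**
Reactants: 7 tert-butyl 4-[(1S)-1-hydroxy-3-methylbutyl]-3-methoxyphenyl carbonate
Product: 8 tert-butyl 4-[(1S)-1-(tert-butyldimethylsilyloxy)-3-methylbutyl]-3-methoxyphenyl carbonate
Conditions: TBSOTf, 2,6-lutidine, CH2Cl2, −78 to −40 °C
Reagents that add atoms: tert-butyldimethylsilyl triflate, CC(C)(C)[Si](C)(C)OS(=O)(=O)C(F)(F)F
Why: Silylation of the secondary benzylic alcohol with the silyl triflate is fast at low temperature and should not touch the tert-butyl carbonate, and the ether protects the carbinol through the base, acylation and triflation steps ahead.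

**Step 6**
Reactants: 8 tert-butyl 4-[(1S)-1-(tert-butyldimethylsilyloxy)-3-methylbutyl]-3-methoxyphenyl carbonate
Product: 9 tert-butyl 3-[(1S)-1-(tert-butyldimethylsilyloxy)-3-methylbutyl]-6-hydroxy-2-methoxybenzoate
Conditions: LiN(iPr)2 (2.2 equiv), THF, −78 to −20 °C; aq. NH4Cl
Reagents that add atoms: none
Why: In this anionic Fries rearrangement the amide base should remove the ring proton flanked by the carbonate and methoxy oxygens (the most acidic one), and the aryllithium then takes the tert-butoxycarbonyl group from O to C to give the salicylate.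

**Step 7**
Reactants: 9 tert-butyl 3-[(1S)-1-(tert-butyldimethylsilyloxy)-3-methylbutyl]-6-hydroxy-2-methoxybenzoate; 10 propargyl bromide
Product: 11 tert-butyl 3-[(1S)-1-(tert-butyldimethylsilyloxy)-3-methylbutyl]-2-methoxy-6-(prop-2-yn-1-yloxy)benzoate
Conditions: propargyl bromide, K2CO3, DMF, rt
Reagents that add atoms: propargyl bromide (10), C#CCBr
Why: Williamson etherification by SN2 at the unhindered propargylic carbon makes the O–C1' bond of the future diaryl ether without any aryl–oxygen coupling.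

**Step 8**
Reactants: 12 methyl but-2-ynoate
Product: 13 methyl (2Z)-3-iodobut-2-enoate
Conditions: NaI, AcOH, 115 °C
Reagents that add atoms: sodium iodide, [Na+].[I-]
Why: Hydroiodination of a 2-ynoate with NaI in acetic acid (conjugate addition of iodide, then anti protonation) is known to give the (Z)-3-iodo-2-enoate.

**Step 9**
Reactants: 11 tert-butyl 3-[(1S)-1-(tert-butyldimethylsilyloxy)-3-methylbutyl]-2-methoxy-6-(prop-2-yn-1-yloxy)benzoate; 13 methyl (2Z)-3-iodobut-2-enoate
Product: 14 methyl (2Z)-6-{2-(tert-butoxycarbonyl)-4-[(1S)-1-(tert-butyldimethylsilyloxy)-3-methylbutyl]-3-methoxyphenoxy}-3-methylhex-2-en-4-ynoate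
Conditions: Pd(PPh3)2Cl2 (3 mol%), CuI (6 mol%), Et3N, THF, rt, degassed
Reagents that add atoms: none
Why: Sonogashira coupling of a terminal alkyne with a vinyl iodide retains the alkene geometry, so the ester ends up cis to the alkyne as the lactonization requires.

**Step 10**
Reactants: 14 methyl (2Z)-6-{2-(tert-butoxycarbonyl)-4-[(1S)-1-(tert-butyldimethylsilyloxy)-3-methylbutyl]-3-methoxyphenoxy}-3-methylhex-2-en-4-ynoate
Product: 15 (2Z)-6-{2-(tert-butoxycarbonyl)-4-[(1S)-1-(tert-butyldimethylsilyloxy)-3-methylbutyl]-3-methoxyphenoxy}-3-methylhex-2-en-4-ynoic acid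
Conditions: LiOH·H2O, THF–H2O, 0 °C to rt; 1 M HCl to pH 3 at 0 °C
Reagents that add atoms: lithium hydroxide, [Li+].[OH-]
Why: Saponification should cleave only the unhindered conjugated methyl ester, because the tert-butyl ester flanked by two ortho substituents resists hydroxide.

**Step 11**
Reactants: 15 (2Z)-6-{2-(tert-butoxycarbonyl)-4-[(1S)-1-(tert-butyldimethylsilyloxy)-3-methylbutyl]-3-methoxyphenoxy}-3-methylhex-2-en-4-ynoic acid
Product: 16 tert-butyl 3-[(1S)-1-(tert-butyldimethylsilyloxy)-3-methylbutyl]-2-methoxy-6-[(4-methyl-2-oxo-2H-pyran-6-yl)methoxy]benzoate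
Conditions: ZnBr2 (0.2 equiv), THF, rt
Reagents that add atoms: none
Why: ZnBr2-catalysed 6-endo-dig lactonization of a (Z)-2-en-4-ynoic acid puts the carboxyl oxygen on the conjugate alkyne carbon and should give the 2-pyrone instead of the 5-exo ylidenebutenolide that silver salts favour.

**Step 12**
Reactants: 16 tert-butyl 3-[(1S)-1-(tert-butyldimethylsilyloxy)-3-methylbutyl]-2-methoxy-6-[(4-methyl-2-oxo-2H-pyran-6-yl)methoxy]benzoate
Product: 18 3-[(1S)-1-(tert-butyldimethylsilyloxy)-3-methylbutyl]-2-methoxy-6-[(4-methyl-2-oxo-2H-pyran-6-yl)methoxy]benzoic acid, via trimethylsilyl ester 17 (not isolated)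
Conditions: TMSOTf, 2,6-lutidine, CH2Cl2, 0 °C; pH 4 aqueous work-up
Reagents that add atoms: none
Why: Silyl triflate-mediated tert-butyl ester cleavage (carbonyl O-silylation, loss of the tert-butyl cation as isobutene, hydrolysis of the silyl ester on work-up) should spare the TBS ether and the pyrone under lutidine buffering, where protic acid would risk ionizing the electron-rich benzylic silyl ether.

**Step 13**
Reactants: 18 3-[(1S)-1-(tert-butyldimethylsilyloxy)-3-methylbutyl]-2-methoxy-6-[(4-methyl-2-oxo-2H-pyran-6-yl)methoxy]benzoic acid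
Product: 21 6-(2,6-dihydroxy-4-methylphenoxy)-3-[(1S)-1-(tert-butyldimethylsilyloxy)-3-methylbutyl]-2-methoxybenzoic acid, via ring-opened keto ester 19 (not isolated), via cyclohexenedione 20 (not isolated)
Conditions: NaOMe (6 equiv), MeOH (0.02 M), 65 °C; 1 M HCl to pH 3 at 0 °C
Reagents that add atoms: none
Why: Proposed new method: methoxide adds to the lactone carbonyl of 18 (present as its carboxylate) and the pyrone opens to the enolate of keto ester 19, whose ester and ketone arms stay cis on the trisubstituted alkene; proton exchange then gives the carbanion on the aryloxy-bearing carbon C1', which adds to the ester carbon C6' and expels methoxide to give dione 20, and enolization to the resorcinol dianion draws the earlier equilibria forward. The closest known reaction types are the base-induced ring transformation of 6-alkyl-2-pyranones and the intramolecular Claisen (Dieckmann-type) cyclization of 5-oxo and 3,5-dioxo esters to cyclohexane-1,3-diones and resorcinols, neither of which has been run with an aryloxy group on the nucleophilic carbon. Ring B closes by C-acylation in a 6-(enolexo)-exo-trig mode. No stereocenter forms, and the silylated (S)-carbinol has no acidic hydrogen that the base could remove. The step needs closure from C1' and not from the more acidic C3' methylene, and acylation at C6' and not at the ring A carboxyl: only C1' reaches the ester through a six-membered transition state (C3' would make a four-membered ring), the Z-alkene inherited from the pyrone holds the two ends together, and the ring A carboxylate is inert to a carbanion, so no benzofuranone can form. The product is symmetric about its C1'–C4' axis, so its two hydroxyls are equivalent and replacing one of them later is unambiguous.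

**Step 14**
Reactants: 21 6-(2,6-dihydroxy-4-methylphenoxy)-3-[(1S)-1-(tert-butyldimethylsilyloxy)-3-methylbutyl]-2-methoxybenzoic acid
Product: 22 2-[(1S)-1-(tert-butyldimethylsilyloxy)-3-methylbutyl]-6-hydroxy-1-methoxy-8-methyl-11H-dibenzo[b,e][1,4]dioxepin-11-one (depsidone)
Conditions: EDC·HCl, DMAP (cat.), CH2Cl2 (0.005 M), rt
Reagents that add atoms: none
Why: Carbodiimide (Steglich-type) lactonization of a 2-(2-hydroxyphenoxy)benzoic acid is a standard closure of the seven-membered depsidone ring, and since the two ring B hydroxyls are equivalent only one lactone can form, leaving one free phenol.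

**Step 15**
Reactants: 22 depsidone phenol
Product: 23 2-[(1S)-1-(tert-butyldimethylsilyloxy)-3-methylbutyl]-1-methoxy-8-methyl-11-oxo-11H-dibenzo[b,e][1,4]dioxepin-6-yl trifluoromethanesulfonate
Conditions: Tf2O, pyridine, CH2Cl2, −20 to 0 °C
Reagents that add atoms: triflic anhydride, O=S(=O)(OS(=O)(=O)C(F)(F)F)C(F)(F)F
Why: O-sulfonylation of the single remaining phenol is routine, and pyridine buffering should keep the silyl ether and the lactone intact.

**Step 16**
Reactants: 23 depsidone triflate; 24 carbon monoxide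
Product: 25 2-[(1S)-1-(tert-butyldimethylsilyloxy)-3-methylbutyl]-1-methoxy-8-methyl-11-oxo-11H-dibenzo[b,e][1,4]dioxepine-6-carbaldehyde
Conditions: Pd(OAc)2 (5 mol%), dppp (5 mol%), CO (1 atm), Et3SiH, Et3N, DMF, 70 °C
Reagents that add atoms: carbon monoxide (24), [C-]#[O+]
Why: Palladium-catalysed reductive carbonylation of an aryl triflate (oxidative addition to zerovalent palladium, CO insertion, hydride transfer from the silane to the acylpalladium) should give the aldehyde under neutral conditions that spare the lactone.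

**Step 17**
Reactants: 25 depsidone aldehyde
Product: 27 3-[(1S)-1-(tert-butyldimethylsilyloxy)-3-methylbutyl]-6-[2-hydroxy-6-(hydroxymethyl)-4-methylphenoxy]-2-methoxybenzoic acid, via hydroxymethyl depsidone 26 (not isolated)
Conditions: NaBH4, THF–H2O, 0 °C; then aq. LiOH, rt; 1 M HCl to pH 3 at 0 °C
Reagents that add atoms: lithium hydroxide, [Li+].[OH-]
Why: Borohydride should reduce the aryl aldehyde much faster than the lactone, hydroxide then cleaves the activated aryl ester by acyl substitution to the carboxylate and the C2' phenoxide, and water in place of methanol avoids a hindered methyl ester.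

**Step 18**
Reactants: 27 silylated seco acid
Product: 28 6-[2-hydroxy-6-(hydroxymethyl)-4-methylphenoxy]-3-[(1S)-1-hydroxy-3-methylbutyl]-2-methoxybenzoic acid (CNP0221397.1)
Conditions: Bu4NF (5 equiv), THF, rt to 40 °C; aq. NH4Cl
Reagents that add atoms: none
Why: Fluoride-induced cleavage of the silyl ether under non-acidic conditions should free the carbinol without ionizing the electron-rich benzylic position, so the (S)-configuration is retained.

**Compound list**
1 | 4-hydroxy-2-methoxybenzaldehyde | COc1cc(O)ccc1C=O | starting material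
2 | di-tert-butyl dicarbonate | CC(C)(C)OC(=O)OC(=O)OC(C)(C)C | starting material
3 | tert-butyl 4-formyl-3-methoxyphenyl carbonate | COc1cc(OC(=O)OC(C)(C)C)ccc1C=O | intermediate
4 | isobutylmagnesium bromide | CC(C)C[Mg]Br | starting material
5 | racemic tert-butyl 4-(1-hydroxy-3-methylbutyl)-3-methoxyphenyl carbonate | COc1cc(OC(=O)OC(C)(C)C)ccc1C(O)CC(C)C | intermediate
6 | tert-butyl 3-methoxy-4-(3-methylbutanoyl)phenyl carbonate | COc1cc(OC(=O)OC(C)(C)C)ccc1C(=O)CC(C)C | intermediate
7 | tert-butyl 4-[(1S)-1-hydroxy-3-methylbutyl]-3-methoxyphenyl carbonate | COc1cc(OC(=O)OC(C)(C)C)ccc1[C@@H](O)CC(C)C | intermediate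
8 | tert-butyl 4-[(1S)-1-(tert-butyldimethylsilyloxy)-3-methylbutyl]-3-methoxyphenyl carbonate | COc1cc(OC(=O)OC(C)(C)C)ccc1[C@@H](O[Si](C)(C)C(C)(C)C)CC(C)C | intermediate
9 | tert-butyl 3-[(1S)-1-(tert-butyldimethylsilyloxy)-3-methylbutyl]-6-hydroxy-2-methoxybenzoate | COc1c([C@@H](O[Si](C)(C)C(C)(C)C)CC(C)C)ccc(O)c1C(=O)OC(C)(C)C | intermediate
10 | propargyl bromide (3-bromoprop-1-yne) | C#CCBr | starting material
11 | tert-butyl 3-[(1S)-1-(tert-butyldimethylsilyloxy)-3-methylbutyl]-2-methoxy-6-(prop-2-yn-1-yloxy)benzoate | COc1c([C@@H](O[Si](C)(C)C(C)(C)C)CC(C)C)ccc(OCC#C)c1C(=O)OC(C)(C)C | intermediate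
12 | methyl but-2-ynoate | CC#CC(=O)OC | starting material
13 | methyl (2Z)-3-iodobut-2-enoate | COC(=O)/C=C(/C)I | intermediate
14 | methyl (2Z)-6-{2-(tert-butoxycarbonyl)-4-[(1S)-1-(tert-butyldimethylsilyloxy)-3-methylbutyl]-3-methoxyphenoxy}-3-methylhex-2-en-4-ynoate | COC(=O)/C=C(/C)C#CCOc1ccc([C@@H](O[Si](C)(C)C(C)(C)C)CC(C)C)c(OC)c1C(=O)OC(C)(C)C | intermediate
15 | (2Z)-6-{2-(tert-butoxycarbonyl)-4-[(1S)-1-(tert-butyldimethylsilyloxy)-3-methylbutyl]-3-methoxyphenoxy}-3-methylhex-2-en-4-ynoic acid | OC(=O)/C=C(/C)C#CCOc1ccc([C@@H](O[Si](C)(C)C(C)(C)C)CC(C)C)c(OC)c1C(=O)OC(C)(C)C | intermediate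
16 | tert-butyl 3-[(1S)-1-(tert-butyldimethylsilyloxy)-3-methylbutyl]-2-methoxy-6-[(4-methyl-2-oxo-2H-pyran-6-yl)methoxy]benzoate | COc1c([C@@H](O[Si](C)(C)C(C)(C)C)CC(C)C)ccc(OCC2=CC(C)=CC(=O)O2)c1C(=O)OC(C)(C)C | intermediate
17 | trimethylsilyl 3-[(1S)-1-(tert-butyldimethylsilyloxy)-3-methylbutyl]-2-methoxy-6-[(4-methyl-2-oxo-2H-pyran-6-yl)methoxy]benzoate (not isolated) | COc1c([C@@H](O[Si](C)(C)C(C)(C)C)CC(C)C)ccc(OCC2=CC(C)=CC(=O)O2)c1C(=O)O[Si](C)(C)C | intermediate
18 | 3-[(1S)-1-(tert-butyldimethylsilyloxy)-3-methylbutyl]-2-methoxy-6-[(4-methyl-2-oxo-2H-pyran-6-yl)methoxy]benzoic acid | COc1c([C@@H](O[Si](C)(C)C(C)(C)C)CC(C)C)ccc(OCC2=CC(C)=CC(=O)O2)c1C(=O)O | intermediate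
19 | 3-[(1S)-1-(tert-butyldimethylsilyloxy)-3-methylbutyl]-2-methoxy-6-{[(4Z)-6-methoxy-4-methyl-2,6-dioxohex-4-en-1-yl]oxy}benzoic acid, the ring-opened methyl (2Z)-6-aryloxy-3-methyl-5-oxohex-2-enoate (not isolated; present as its sodium salts) | COC(=O)/C=C(/C)CC(=O)COc1ccc([C@@H](O[Si](C)(C)C(C)(C)C)CC(C)C)c(OC)c1C(=O)O | intermediate
20 | 3-[(1S)-1-(tert-butyldimethylsilyloxy)-3-methylbutyl]-2-methoxy-6-[(4-methyl-2,6-dioxocyclohex-3-en-1-yl)oxy]benzoic acid (not isolated) | COc1c([C@@H](O[Si](C)(C)C(C)(C)C)CC(C)C)ccc(OC2C(=O)CC(C)=CC2=O)c1C(=O)O | intermediate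
21 | 6-(2,6-dihydroxy-4-methylphenoxy)-3-[(1S)-1-(tert-butyldimethylsilyloxy)-3-methylbutyl]-2-methoxybenzoic acid | COc1c([C@@H](O[Si](C)(C)C(C)(C)C)CC(C)C)ccc(Oc2c(O)cc(C)cc2O)c1C(=O)O | intermediate
22 | 2-[(1S)-1-(tert-butyldimethylsilyloxy)-3-methylbutyl]-6-hydroxy-1-methoxy-8-methyl-11H-dibenzo[b,e][1,4]dioxepin-11-one | COc1c([C@@H](O[Si](C)(C)C(C)(C)C)CC(C)C)ccc2c1C(=O)Oc1cc(C)cc(O)c1O2 | intermediate
23 | 2-[(1S)-1-(tert-butyldimethylsilyloxy)-3-methylbutyl]-1-methoxy-8-methyl-11-oxo-11H-dibenzo[b,e][1,4]dioxepin-6-yl trifluoromethanesulfonate | COc1c([C@@H](O[Si](C)(C)C(C)(C)C)CC(C)C)ccc2c1C(=O)Oc1cc(C)cc(OS(=O)(=O)C(F)(F)F)c1O2 | intermediate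
24 | carbon monoxide | [C-]#[O+] | starting material
25 | 2-[(1S)-1-(tert-butyldimethylsilyloxy)-3-methylbutyl]-1-methoxy-8-methyl-11-oxo-11H-dibenzo[b,e][1,4]dioxepine-6-carbaldehyde | COc1c([C@@H](O[Si](C)(C)C(C)(C)C)CC(C)C)ccc2c1C(=O)Oc1cc(C)cc(C=O)c1O2 | intermediate
26 | 2-[(1S)-1-(tert-butyldimethylsilyloxy)-3-methylbutyl]-6-(hydroxymethyl)-1-methoxy-8-methyl-11H-dibenzo[b,e][1,4]dioxepin-11-one (not isolated) | COc1c([C@@H](O[Si](C)(C)C(C)(C)C)CC(C)C)ccc2c1C(=O)Oc1cc(C)cc(CO)c1O2 | intermediate
27 | 3-[(1S)-1-(tert-butyldimethylsilyloxy)-3-methylbutyl]-6-[2-hydroxy-6-(hydroxymethyl)-4-methylphenoxy]-2-methoxybenzoic acid | COc1c([C@@H](O[Si](C)(C)C(C)(C)C)CC(C)C)ccc(Oc2c(O)cc(C)cc2CO)c1C(=O)O | intermediate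
28 | 6-[2-hydroxy-6-(hydroxymethyl)-4-methylphenoxy]-3-[(1S)-1-hydroxy-3-methylbutyl]-2-methoxybenzoic acid | COc1c([C@@H](O)CC(C)C)ccc(Oc2c(O)cc(C)cc2CO)c1C(=O)O | target

**Count**
Total: 18 steps. Longest linear sequence: 17 steps (steps 1–7 and 9–18 from 1); step 8 is a one-step side branch.

**Steps most likely to fail**

1. Step 13 (the proposed new method). The opened enolate may rest as the unreactive extended dienolate or drift to the E-alkene so that C-acylation stalls, or methoxide may add in conjugate fashion and degrade the chain. The fallback builds the diaryl ether by a conventional SNAr reaction; it leaves the route at phenol 9 and rejoins it at 27. Commercial 2-fluoro-5-methylphenol would be benzylated (BnBr, K2CO3, DMF) to 2-(benzyloxy)-1-fluoro-4-methylbenzene F1. Lithiation next to fluorine (LiN(iPr)2, THF, −78 °C) and a DMF quench would give 3-(benzyloxy)-2-fluoro-5-methylbenzaldehyde F2. Displacement of the aldehyde-activated fluoride by 9 (Cs2CO3, DMSO, 100 °C) would give tert-butyl 6-[2-(benzyloxy)-6-formyl-4-methylphenoxy]-3-[(1S)-1-(tert-butyldimethylsilyloxy)-3-methylbutyl]-2-methoxybenzoate F3. NaBH4 would reduce it to the benzylic alcohol, tert-butyl 6-[2-(benzyloxy)-6-(hydroxymethyl)-4-methylphenoxy]-3-[(1S)-1-(tert-butyldimethylsilyloxy)-3-methylbutyl]-2-methoxybenzoate F4. Hydrogenolysis (H2, Pd/C, EtOAc) would free the phenol, tert-butyl 3-[(1S)-1-(tert-butyldimethylsilyloxy)-3-methylbutyl]-6-[2-hydroxy-6-(hydroxymethyl)-4-methylphenoxy]-2-methoxybenzoate F5. Ester cleavage with TMSOTf and 2,6-lutidine, with a mild aqueous work-up that also removes transient trimethylsilyl ethers, would give 27.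

2. Step 6. Deprotonation may occur at the other ortho position of the carbonate, because the methoxy group, pushed toward the doubly activated site by the neighbouring side chain, shields it. The fallback replaces the acyl shift by a chelation-directed lithiation with an external electrophile; it leaves the route at carbonate 8 and rejoins it at 9. Methanolysis of the carbonate (K2CO3, MeOH) would give 4-[(1S)-1-(tert-butyldimethylsilyloxy)-3-methylbutyl]-3-methoxyphenol F6. MOMCl and iPr2NEt would convert it into 1-[(1S)-1-(tert-butyldimethylsilyloxy)-3-methylbutyl]-2-methoxy-4-(methoxymethoxy)benzene F7. Lithiation between the two ether oxygens (n-BuLi, TMEDA, THF, −78 to 0 °C) and trapping with Boc2O would give tert-butyl 3-[(1S)-1-(tert-butyldimethylsilyloxy)-3-methylbutyl]-2-methoxy-6-(methoxymethoxy)benzoate F8. Removal of the acetal with ZnBr2 and n-PrSH (CH2Cl2, 0 °C) would give 9.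

3. Step 11. Closure may go 5-exo-dig to the ylidenebutenolide, since the electron-withdrawing aryloxymethyl group disfavours attack at the distal alkyne carbon. The fallback attaches a preformed pyrone; it leaves the route at phenol 9 and rejoins it at 16. Commercial 4,6-dimethyl-2H-pyran-2-one would be oxidized at its 6-methyl group (SeO2, dioxane, heat) to 4-methyl-2-oxo-2H-pyran-6-carbaldehyde F9. NaBH4 at 0 °C would reduce it to 6-(hydroxymethyl)-4-methyl-2H-pyran-2-one F10. Mitsunobu etherification of F10 with 9 (PPh3, DIAD, THF) would give 16.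

**Further compounds**
F1 | step 13 | 2-(benzyloxy)-1-fluoro-4-methylbenzene | Cc1ccc(F)c(OCc2ccccc2)c1
F2 | step 13 | 3-(benzyloxy)-2-fluoro-5-methylbenzaldehyde | Cc1cc(C=O)c(F)c(OCc2ccccc2)c1
F3 | step 13 | tert-butyl 6-[2-(benzyloxy)-6-formyl-4-methylphenoxy]-3-[(1S)-1-(tert-butyldimethylsilyloxy)-3-methylbutyl]-2-methoxybenzoate | COc1c([C@@H](O[Si](C)(C)C(C)(C)C)CC(C)C)ccc(Oc2c(OCc3ccccc3)cc(C)cc2C=O)c1C(=O)OC(C)(C)C
F4 | step 13 | tert-butyl 6-[2-(benzyloxy)-6-(hydroxymethyl)-4-methylphenoxy]-3-[(1S)-1-(tert-butyldimethylsilyloxy)-3-methylbutyl]-2-methoxybenzoate | COc1c([C@@H](O[Si](C)(C)C(C)(C)C)CC(C)C)ccc(Oc2c(OCc3ccccc3)cc(C)cc2CO)c1C(=O)OC(C)(C)C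
F5 | step 13 | tert-butyl 3-[(1S)-1-(tert-butyldimethylsilyloxy)-3-methylbutyl]-6-[2-hydroxy-6-(hydroxymethyl)-4-methylphenoxy]-2-methoxybenzoate | COc1c([C@@H](O[Si](C)(C)C(C)(C)C)CC(C)C)ccc(Oc2c(O)cc(C)cc2CO)c1C(=O)OC(C)(C)C
F6 | step 6 | 4-[(1S)-1-(tert-butyldimethylsilyloxy)-3-methylbutyl]-3-methoxyphenol | COc1cc(O)ccc1[C@@H](O[Si](C)(C)C(C)(C)C)CC(C)C
F7 | step 6 | 1-[(1S)-1-(tert-butyldimethylsilyloxy)-3-methylbutyl]-2-methoxy-4-(methoxymethoxy)benzene | COCOc1ccc([C@@H](O[Si](C)(C)C(C)(C)C)CC(C)C)c(OC)c1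
F8 | step 6 | tert-butyl 3-[(1S)-1-(tert-butyldimethylsilyloxy)-3-methylbutyl]-2-methoxy-6-(methoxymethoxy)benzoate | COCOc1ccc([C@@H](O[Si](C)(C)C(C)(C)C)CC(C)C)c(OC)c1C(=O)OC(C)(C)C
F9 | step 11 | 4-methyl-2-oxo-2H-pyran-6-carbaldehyde | CC1=CC(=O)OC(C=O)=C1
F10 | step 11 | 6-(hydroxymethyl)-4-methyl-2H-pyran-2-one | CC1=CC(=O)OC(CO)=C1
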